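**Plan**

- Retrosynthesis: cut the C1'–O acyl bond (ester), take the quinone back to a 1,4-diol, cut C2=C3 of ring B (ring-closing metathesis), then C1–C2 and C3–C4 (two carbonyl additions to a ring A dialdehyde), and in the side chain C1'–C2' (allylboration) and C3'=C4' (cross-metathesis).
- Enabling feature: in ring B the C2=C3 alkene is trisubstituted, C2 carries the C1' side chain, and C1 and C4 sit on the ortho carbons C8a and C4a of ring A. A vinyl carbinol and a 2-substituted allyl carbinol placed ortho on ring A can therefore be stitched together at C2=C3.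
- Forward order: ring A enters intact as 3,6-bis(methoxymethoxy)phthalaldehyde and the side chain as a chiral 2-bromoallyl silyl ether. A vinyllithium and a vinyl Grignard addition join them, ring B closes by metathesis and is oxidised to the quinone, and esterification and acid deprotection finish.
- Stereochemistry: the only stereocentre, C1' (R), comes from reagent-controlled Brown allylboration of 2-bromoacrolein and is never a reacting centre afterwards. The mixed C1/C4 carbinol centres are erased by oxidation.

Key step: step 8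

Assumption: the allylborane made from (+)-Ipc2BOMe (the (−)-α-pinene series) is taken to deliver allyl to the aldehyde face that gives (3R)-7, the mirror image of the (S)-sense known for the (+)-α-pinene reagent with benzaldehyde; should the sense prove opposite, the enantiomeric borinate would be used. 2-Bromoacrolein is used freshly distilled.

**Route**

Step 1
Reactants: 1 2,3-dicyanohydroquinone
Product: 2 3,6-bis(methoxymethoxy)benzene-1,2-dicarbonitrile
Conditions: NaH, MOMCl, DMF, 0 °C→rt
Reagents that add atoms: chloromethyl methyl ether (MOMCl), COCCl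
Why: Williamson-type O-alkylation of the two acidic phenoxides should give the bis-acetal, which tolerates the hydride, organolithium, Grignard and metathesis steps that follow.

Step 2
Reactants: 2 3,6-bis(methoxymethoxy)benzene-1,2-dicarbonitrile
Product: 4 3,6-bis(methoxymethoxy)benzene-1,2-dicarbaldehyde, via bis(N-diisobutylalumino)aldimine 3 (not isolated)
Conditions: i-Bu2AlH (2.6 equiv), toluene, −78→−40 °C; then 10% aq. tartaric acid, 0 °C
Reagents that add atoms: water, O
Why: Partial nitrile reduction with i-Bu2AlH should stop at the N-aluminoaldimine at low temperature, and brief mild acid hydrolysis then frees both formyl groups without cleaving the aryl MOM ethers.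

Step 3
Reactants: 5 2-bromoacrolein
Product: 7 (3R)-2-bromohexa-1,5-dien-3-ol, via diisopinocampheylborinate ester 6 (not isolated)
Conditions: (+)-Ipc2BOMe, CH2=CHCH2MgBr, Et2O, 0 °C→rt; then 5, −78 °C; then 3 M NaOH, 30% H2O2, 0 °C→rt
Reagents that add atoms: allylmagnesium bromide, C=CC[Mg]Br
Why: Brown asymmetric allylboration transfers allyl through a closed chair (Zimmerman–Traxler) transition state in which the isopinocampheyl groups of the (−)-α-pinene series select the aldehyde face that gives the (3R)-carbinol, so the new stereocentre is set by the reagent alone.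

Step 4
Reactants: 7 (3R)-2-bromohexa-1,5-dien-3-ol
Product: 8 [(3R)-2-bromohexa-1,5-dien-3-yl]oxy(tert-butyl)dimethylsilane
Conditions: TBSCl, imidazole, DMF, rt
Reagents that add atoms: tert-butyldimethylsilyl chloride, CC(C)(C)[Si](C)(C)Cl
Why: Standard imidazole-promoted silylation of a secondary alcohol should give a silyl ether that withstands t-BuLi, Grignard reagent, metathesis and MnO2 and is later removed by fluoride.

Step 5
Reactants: 8 [(3R)-2-bromohexa-1,5-dien-3-yl]oxy(tert-butyl)dimethylsilane
Product: 9 [(3R)-2-bromo-6-methylhepta-1,5-dien-3-yl]oxy(tert-butyl)dimethylsilane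
Conditions: 2-methylbut-2-ene (excess), second-generation Grubbs catalyst RuCl2(=CHPh)(PCy3)(H2IMes) (3 mol %), CH2Cl2, 40 °C
Reagents that add atoms: 2-methylbut-2-ene, CC=C(C)C
Why: Olefin cross-metathesis with 2-methylbut-2-ene should convert the terminal allyl group into the linear prenyl group, which a direct prenylboration would not give because it delivers the branched 1,1-dimethylallyl isomer; the hindered, electron-poor 2-bromoalkene is a spectator.

Step 6
Reactants: 9 [(3R)-2-bromo-6-methylhepta-1,5-dien-3-yl]oxy(tert-butyl)dimethylsilane; 4 3,6-bis(methoxymethoxy)benzene-1,2-dicarbaldehyde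
Product: 11 3-[(3R)-3-(tert-butyldimethylsilyloxy)-6-methylhepta-1,5-dien-2-yl]-4,7-bis(methoxymethoxy)-1,3-dihydro-2-benzofuran-1-ol (epimers at C1 and C3), via (3R)-3-(tert-butyldimethylsilyloxy)-6-methylhepta-1,5-dien-2-yllithium 10 (not isolated)
Conditions: t-BuLi (2.05 equiv), Et2O, −78 °C; then 4 (1.2 equiv), THF, −78 °C; aq. NH4Cl
Reagents that add atoms: none
Why: Bromine–lithium exchange gives the vinyllithium without touching C1', and its 1,2-addition to one formyl group of the symmetric dialdehyde should produce an alkoxide that closes onto the neighbouring formyl group as a lactolate, masking it against a second addition; the new carbinol and lactol centres form as mixtures that are erased in step 9.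

Step 7
Reactants: 11 3-[(3R)-3-(tert-butyldimethylsilyloxy)-6-methylhepta-1,5-dien-2-yl]-4,7-bis(methoxymethoxy)-1,3-dihydro-2-benzofuran-1-ol
Product: 13 (3R)-3-(tert-butyldimethylsilyloxy)-1-[2-(1-hydroxyprop-2-enyl)-3,6-bis(methoxymethoxy)phenyl]-6-methyl-2-methylidenehept-5-en-1-ol (epimers at both free carbinols), via open-chain bromomagnesium alkoxide aldehyde 12 (not isolated)
Conditions: CH2=CHMgBr (4 equiv), THF, 0 °C→rt; aq. NH4Cl
Reagents that add atoms: vinylmagnesium bromide, C=C[Mg]Br
Why: Grignard addition to a lactol: the first equivalent deprotonates the lactol, whose magnesium salt opens to the hydroxy aldehyde, and a further equivalent adds to the formyl group to give the ortho bis(allylic alcohol) with no stereocontrol needed.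

Step 8
Reactants: 13 (3R)-3-(tert-butyldimethylsilyloxy)-1-[2-(1-hydroxyprop-2-enyl)-3,6-bis(methoxymethoxy)phenyl]-6-methyl-2-methylidenehept-5-en-1-ol
Product: 14 2-[(1R)-1-(tert-butyldimethylsilyloxy)-4-methylpent-3-enyl]-5,8-bis(methoxymethoxy)-1,4-dihydronaphthalene-1,4-diol (epimers at C1 and C4)
Conditions: second-generation Grubbs catalyst RuCl2(=CHPh)(PCy3)(H2IMes) (5 mol %), 1,4-benzoquinone (10 mol %), CH2Cl2 (0.005 M), 40 °C
Reagents that add atoms: none
Why: The ruthenium benzylidene first exchanges with the unhindered monosubstituted vinyl group of 13, and the resulting alkylidene adds across the 1,1-disubstituted alkene on the neighbouring benzylic arm to form a ruthenacyclobutane whose cycloreversion releases the cyclohexene and a ruthenium methylidene that carries the chain with loss of ethene. The closest known reaction type is ring-closing metathesis of ortho-bis(1-hydroxyallyl)benzenes to 1,4-dihydronaphthalene-1,4-diols, here with a 2-substituted allylic partner so that the ring alkene formed is trisubstituted. Ring B closes as a six-membered carbocycle by forming C2=C3 between the two side arms, with the ortho arene carbons C4a and C8a acting as a rigid two-atom tether that keeps the alkenes within reach. No stereocentre is created: C1' is a spectator and the mixed C1/C4 carbinol configurations are removed in step 9. Site selectivity among three alkenes is needed and should follow from substitution and ring size, since the vinyl group loads the catalyst, the 1,1-disubstituted alkene is the only partner that gives a six-membered ring, and the trisubstituted prenyl alkene is a poor partner that could only close a four- or nine-membered ring. High dilution should suppress dimerisation at the vinyl group, and the catalytic 1,4-benzoquinone should suppress ruthenium hydride isomerisation of the allylic carbinols to ketones.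

Step 9
Reactants: 14 2-[(1R)-1-(tert-butyldimethylsilyloxy)-4-methylpent-3-enyl]-5,8-bis(methoxymethoxy)-1,4-dihydronaphthalene-1,4-diol
Product: 16 2-[(1R)-1-(tert-butyldimethylsilyloxy)-4-methylpent-3-enyl]-5,8-bis(methoxymethoxy)naphthalene-1,4-dione, via 4-hydroxynaphthalen-1(4H)-one 15 (not isolated)
Conditions: MnO2 (activated, excess), CH2Cl2, rt
Reagents that add atoms: none
Why: MnO2 oxidation of allylic and benzylic alcohols should take both carbinols to the ene-dione, the less hindered C4 carbinol expected first, and any hydroxy enone that tautomerises to the naphthalene-1,4-diol is oxidised to the same quinone.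

Step 10
Reactants: 16 2-[(1R)-1-(tert-butyldimethylsilyloxy)-4-methylpent-3-enyl]-5,8-bis(methoxymethoxy)naphthalene-1,4-dione
Product: 17 2-[(1R)-1-hydroxy-4-methylpent-3-enyl]-5,8-bis(methoxymethoxy)naphthalene-1,4-dione
Conditions: HF·pyridine, pyridine, THF, 0 °C→rt
Reagents that add atoms: none
Why: Buffered fluoride desilylation should free the C1' alcohol while leaving the aryl MOM ethers intact, and it avoids the basic conditions under which the quinone and the C1'–H next to it would be at risk.

Step 11
Reactants: 18 3-hydroxy-3-methylbutanoic acid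
Product: 20 3-methyl-3-(triethylsilyloxy)butanoic acid, via triethylsilyl 3-methyl-3-(triethylsilyloxy)butanoate 19 (not isolated)
Conditions: Et3SiOTf (2.3 equiv), 2,6-lutidine, CH2Cl2, 0 °C; then K2CO3, MeOH/H2O, 0 °C; aq. KHSO4 to pH 4
Reagents that add atoms: triethylsilyl trifluoromethanesulfonate, CC[Si](CC)(CC)OS(=O)(=O)C(F)(F)F
Why: Silyl triflate silylation covers both the tertiary alcohol and the acid, and selective hydrolysis of the far more labile silyl ester should leave the tertiary silyl ether, so the hydroxyl cannot interfere with carboxyl activation.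

Step 12
Reactants: 17 2-[(1R)-1-hydroxy-4-methylpent-3-enyl]-5,8-bis(methoxymethoxy)naphthalene-1,4-dione; 20 3-methyl-3-(triethylsilyloxy)butanoic acid
Product: 21 (1R)-1-[5,8-bis(methoxymethoxy)-1,4-dioxo-1,4-dihydronaphthalen-2-yl]-4-methylpent-3-enyl 3-methyl-3-(triethylsilyloxy)butanoate
Conditions: 20 (1.5 equiv), DCC, DMAP (0.2 equiv), CH2Cl2, 0 °C→rt
Reagents that add atoms: none
Why: Steglich esterification acylates the secondary C1' alcohol on oxygen with retention, as is well established for the side-chain hydroxyl of this naphthoquinone class.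

Step 13
Reactants: 21 (1R)-1-[5,8-bis(methoxymethoxy)-1,4-dioxo-1,4-dihydronaphthalen-2-yl]-4-methylpent-3-enyl 3-methyl-3-(triethylsilyloxy)butanoate
Product: 22 beta-HIVS
Conditions: 3 M aq. HCl, THF, 0 °C→rt
Reagents that add atoms: none
Why: Acid-catalysed acetal hydrolysis should remove the two aryl MOM groups, helped by the hydrogen bond each freed phenol forms to the peri carbonyl, and the tertiary triethylsilyl ether falls under the same conditions; the three groups leave in no fixed order, and the acylated C1' oxygen cannot cyclise onto the prenyl alkene.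

**Compound list**

1 | 2,3-dicyanohydroquinone (3,6-dihydroxybenzene-1,2-dicarbonitrile) | N#Cc1c(O)ccc(O)c1C#N | starting material
2 | 3,6-bis(methoxymethoxy)benzene-1,2-dicarbonitrile | COCOc1ccc(OCOC)c(C#N)c1C#N | intermediate
3 | bis(N-diisobutylalumino)aldimine of 4 | COCOc1ccc(OCOC)c(C=N[Al](CC(C)C)CC(C)C)c1C=N[Al](CC(C)C)CC(C)C | intermediate
4 | 3,6-bis(methoxymethoxy)benzene-1,2-dicarbaldehyde | COCOc1ccc(OCOC)c(C=O)c1C=O | intermediate
5 | 2-bromoacrolein (2-bromoprop-2-enal) | C=C(Br)C=O | starting material
6 | (3R)-2-bromohexa-1,5-dien-3-yl diisopinocampheylborinate, isopinocampheyl groups of the (−)-α-pinene series | C=CC[C@@H](OB([C@H]1C[C@H](C2(C)C)C[C@H]2[C@@H]1C)[C@H]1C[C@H](C2(C)C)C[C@H]2[C@@H]1C)C(Br)=C | intermediate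
7 | (3R)-2-bromohexa-1,5-dien-3-ol | C=CC[C@@H](O)C(Br)=C | intermediate
8 | [(3R)-2-bromohexa-1,5-dien-3-yl]oxy(tert-butyl)dimethylsilane | C=CC[C@@H](O[Si](C)(C)C(C)(C)C)C(Br)=C | intermediate
9 | [(3R)-2-bromo-6-methylhepta-1,5-dien-3-yl]oxy(tert-butyl)dimethylsilane | C=C(Br)[C@H](O[Si](C)(C)C(C)(C)C)CC=C(C)C | intermediate
10 | (3R)-3-(tert-butyldimethylsilyloxy)-6-methylhepta-1,5-dien-2-yllithium | [Li]C(=C)[C@H](O[Si](C)(C)C(C)(C)C)CC=C(C)C | intermediate
11 | 3-[(3R)-3-(tert-butyldimethylsilyloxy)-6-methylhepta-1,5-dien-2-yl]-4,7-bis(methoxymethoxy)-1,3-dihydro-2-benzofuran-1-ol, epimers at C1 and C3 | OC1OC(C(=C)[C@H](O[Si](C)(C)C(C)(C)C)CC=C(C)C)c2c(OCOC)ccc(OCOC)c21 | intermediate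
12 | bromomagnesium alkoxide of (3R)-3-(tert-butyldimethylsilyloxy)-1-[2-formyl-3,6-bis(methoxymethoxy)phenyl]-6-methyl-2-methylidenehept-5-en-1-ol, epimers at C1 | O=Cc1c(OCOC)ccc(OCOC)c1C(O[Mg]Br)C(=C)[C@H](O[Si](C)(C)C(C)(C)C)CC=C(C)C | intermediate
13 | (3R)-3-(tert-butyldimethylsilyloxy)-1-[2-(1-hydroxyprop-2-enyl)-3,6-bis(methoxymethoxy)phenyl]-6-methyl-2-methylidenehept-5-en-1-ol, epimers at both free carbinols | C=CC(O)c1c(OCOC)ccc(OCOC)c1C(O)C(=C)[C@H](O[Si](C)(C)C(C)(C)C)CC=C(C)C | intermediate
14 | 2-[(1R)-1-(tert-butyldimethylsilyloxy)-4-methylpent-3-enyl]-5,8-bis(methoxymethoxy)-1,4-dihydronaphthalene-1,4-diol, epimers at C1 and C4 | CC(C)=CC[C@@H](O[Si](C)(C)C(C)(C)C)C1=CC(O)c2c(OCOC)ccc(OCOC)c2C1O | intermediate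
15 | 3-[(1R)-1-(tert-butyldimethylsilyloxy)-4-methylpent-3-enyl]-4-hydroxy-5,8-bis(methoxymethoxy)naphthalen-1(4H)-one, epimers at C4 | CC(C)=CC[C@@H](O[Si](C)(C)C(C)(C)C)C1=CC(=O)c2c(OCOC)ccc(OCOC)c2C1O | intermediate
16 | 2-[(1R)-1-(tert-butyldimethylsilyloxy)-4-methylpent-3-enyl]-5,8-bis(methoxymethoxy)naphthalene-1,4-dione | CC(C)=CC[C@@H](O[Si](C)(C)C(C)(C)C)C1=CC(=O)c2c(OCOC)ccc(OCOC)c2C1=O | intermediate
17 | 2-[(1R)-1-hydroxy-4-methylpent-3-enyl]-5,8-bis(methoxymethoxy)naphthalene-1,4-dione | CC(C)=CC[C@@H](O)C1=CC(=O)c2c(OCOC)ccc(OCOC)c2C1=O | intermediate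
18 | 3-hydroxy-3-methylbutanoic acid | CC(C)(O)CC(=O)O | starting material
19 | triethylsilyl 3-methyl-3-(triethylsilyloxy)butanoate | CC[Si](CC)(CC)OC(C)(C)CC(=O)O[Si](CC)(CC)CC | intermediate
20 | 3-methyl-3-(triethylsilyloxy)butanoic acid | CC[Si](CC)(CC)OC(C)(C)CC(=O)O | intermediate
21 | (1R)-1-[5,8-bis(methoxymethoxy)-1,4-dioxo-1,4-dihydronaphthalen-2-yl]-4-methylpent-3-enyl 3-methyl-3-(triethylsilyloxy)butanoate | CC(C)=CC[C@@H](OC(=O)CC(C)(C)O[Si](CC)(CC)CC)C1=CC(=O)c2c(OCOC)ccc(OCOC)c2C1=O | intermediate
22 | beta-HIVS, (1R)-1-(5,8-dihydroxy-1,4-dioxo-1,4-dihydronaphthalen-2-yl)-4-methylpent-3-enyl 3-hydroxy-3-methylbutanoate | CC(C)=CC[C@@H](OC(=O)CC(C)(C)O)C1=CC(=O)c2c(O)ccc(O)c2C1=O | target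

**Step count**

Total: 13 steps. Longest linear sequence: 10 steps (steps 3, 4, 5, 6, 7, 8, 9, 10, 12, 13, from 2-bromoacrolein).

**Steps most likely to fail, with fallbacks**

Step 8. Ruthenium hydride isomerisation of the free allylic carbinols to ketones, or dehydrative aromatisation of the dihydronaphthalenediol as it forms, may outpace closure onto the hindered 1,1-disubstituted alkene. The fallback sets out from 13 and masks both carbinols before the metathesis. Acetylation (Ac2O, DMAP, pyridine) would give (3R)-1-[2-(1-acetoxyprop-2-enyl)-3,6-bis(methoxymethoxy)phenyl]-3-(tert-butyldimethylsilyloxy)-6-methyl-2-methylidenehept-5-enyl acetate F1. Ring closure with the second-generation Hoveyda–Grubbs catalyst RuCl2(=CH-C6H4-2-O-i-Pr)(H2IMes) in toluene at 80 °C would give 2-[(1R)-1-(tert-butyldimethylsilyloxy)-4-methylpent-3-enyl]-5,8-bis(methoxymethoxy)-1,4-dihydronaphthalene-1,4-diyl diacetate F2. Methanolysis (K2CO3, MeOH, 0 °C) then comes back to the route at 14, which is oxidised at once as in step 9.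

Step 6. The α-silyloxy vinyllithium may suffer oxygen-to-carbon silyl migration or protonation before it adds, and a second addition to the dialdehyde may compete if lactolate formation is slow. The fallback sets out from 9 and 4 and replaces the preformed organolithium by a Nozaki–Hiyama–Kishi coupling (CrCl2, catalytic NiCl2, DMF/THF, rt). The organochromium species forms in the presence of the aldehyde, adds chemoselectively, and its alkoxide closes to the same lactol. This fallback makes no new compound (F0) and comes back to the route at 11.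

Step 13. Acid exposure long enough to cleave both aryl acetals may also dehydrate the tertiary carbinol or solvolyse the C1' ester. The fallback sets out from 16 and moves the acid step ahead of the esterification. Global deprotection (HCl, MeOH/THF, rt) would give shikonin F3. Steglich esterification of F3 with 20 (DCC, DMAP, CH2Cl2), in which the peri-hydrogen-bonded phenols are not acylated, would give (1R)-1-(5,8-dihydroxy-1,4-dioxo-1,4-dihydronaphthalen-2-yl)-4-methylpent-3-enyl 3-methyl-3-(triethylsilyloxy)butanoate F4. HF·pyridine in THF then removes the silyl group under near-neutral conditions and comes back to the route at 22.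

**Further compounds**

F1 | step 8 | (3R)-1-[2-(1-acetoxyprop-2-enyl)-3,6-bis(methoxymethoxy)phenyl]-3-(tert-butyldimethylsilyloxy)-6-methyl-2-methylidenehept-5-enyl acetate | C=CC(OC(C)=O)c1c(OCOC)ccc(OCOC)c1C(OC(C)=O)C(=C)[C@H](O[Si](C)(C)C(C)(C)C)CC=C(C)C
F2 | step 8 | 2-[(1R)-1-(tert-butyldimethylsilyloxy)-4-methylpent-3-enyl]-5,8-bis(methoxymethoxy)-1,4-dihydronaphthalene-1,4-diyl diacetate | CC(C)=CC[C@@H](O[Si](C)(C)C(C)(C)C)C1=CC(OC(C)=O)c2c(OCOC)ccc(OCOC)c2C1OC(C)=O
F0 | step 6 | none | none
F3 | step 13 | shikonin, 5,8-dihydroxy-2-[(1R)-1-hydroxy-4-methylpent-3-enyl]naphthalene-1,4-dione | CC(C)=CC[C@@H](O)C1=CC(=O)c2c(O)ccc(O)c2C1=O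
F4 | step 13 | (1R)-1-(5,8-dihydroxy-1,4-dioxo-1,4-dihydronaphthalen-2-yl)-4-methylpent-3-enyl 3-methyl-3-(triethylsilyloxy)butanoate | CC(C)=CC[C@@H](OC(=O)CC(C)(C)O[Si](CC)(CC)CC)C1=CC(=O)c2c(O)ccc(O)c2C1=O
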